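Decide first whether the violet flask is worth leaving until 25 min; that turns on who takes the acid set free.

all flasks: electrophile 0.25 M

| run | nucleophile | free base | remark | time |
|---|---|---|---|---|
| violet | 0.50 M | 0.20 M | the very flask that is asked about, followed so far |  |
| blue | 0.50 M | 0.10 M | run made earlier |  |
| flask | 0.500 M | 0.200 M |  | 25 min |

| run | time / min | electrophile / % | target / % |
|---|---|---|---|
| violet | 0.250 | 94.0 | 6.4 |
| violet | 0.417 | 89.9 | 10.4 |
| violet | 0.667 | 84.1 | 14.7 |
| violet | 1.00 | 78.2 | 21.0 |
| violet | 2.00 | 63.3 | 35.2 |
| violet | 3.00 | 54.6 | 45.4 |
| blue | 1.50 | 70.5 | 29.0 |
| blue | 3.00 | 55.2 | 45.8 |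
| blue | 5.00 | 41.5 | 58.6 |
| blue | 6.00 | 36.4 | 63.0 |
| blue | 8.00 | 30.5 | 69.3 |
| blue | 10.0 | 25.4 | 74.8 |

(readings scatter by 0.5 percentage points)

- steps that have been proposed: acid set free + free base <-> salt of the base; electrophile + nucleophile <-> acid set free + target; nucleophile + acid set free <-> protonated nucleophile
- the earlier runs do not show how much of nucleophile is bound; that part of a forecast is a guess

1. part of the electrophile that has reacted at 25 min
2. share of the unused nucleophile that is free and not bound as protonated nucleophile, at 25 min

Two views stand. I say the nucleophile takes the acid. Doubling the free base from 0.10 M to 0.20 M moved the electrophile at 3.00 min by 0.6 percentage points, which is within the scatter of two readings. So each electrophile reacted costs two nucleophile, one to react and one to be protonated.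

I therefore carry the reach, c(nucleophile) charged over twice c(electrophile) charged: the part of the electrophile the nucleophile can pay for. Here it is 100 %, so both should fall together, and the share of electrophile left should go as one over one plus time over a constant. The last blue reading gives that constant as 3.40 min. My reckoning at 25 min is then 88.0 % reacted and 21.4 % free.

The forecast takes the other side, that “the base and nucleophile bind acid about equally well”. It gives 92.7 % (89 % to 96 %) and 50 % (38 % to 68 %), and it differs from my reckoning on both.

The flask gives 89.2 % reacted and 29.2 % free, which is below the forecast's range but above my figure.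

    acid set free + free base ⇌ salt of the base, settled at all times (K = 690 M⁻¹)
    electrophile + nucleophile ⇌ acid set free + target (K = 1.10, k = 0.00930 M⁻¹ s⁻¹)
    nucleophile + acid set free ⇌ protonated nucleophile, settled at all times (K = 11000 M⁻¹)

Constant times charge stands at 5500 for the nucleophile's pairing with the acid and 140 for the free base's. At 25.0 min the flask holds 0.196 M protonated nucleophile against 0.0264 M salt of the base, and with a reach of 100 %, 11 % of the electrophile remains and 16 % of the charged nucleophile is still free.

With 0.20 M nucleophile the reach falls to 40.0 %, making the nucleophile the limiting reagent, so I expect a stall near there. That neighbour flask reaches 47.3 %, and it holds 0.0686 M protonated nucleophile and 0.0492 M salt of the base.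

All runs are calculated from invented constants; the scatter is artificial.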